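**Retrosynthetic overview**

1. Target 16 is a (6S)-5,6-dihydropyran-2-one carrying the C1′–C15′ chain (6′/4′ anti, 4′/2′ syn, 2′/6 anti). Late disconnections: O–PMB cleavage, C4′ carbinol by syn reduction of β-hydroxy ketone 13, and C2′–C3′ by a 1,5-anti boron aldol between methyl ketone 5 (C3′–C15′, carries C6′) and lactone aldehyde 10 (ring, C1′, C2′).
2. Aldehyde 10 comes from enol acetate 8, and 8 from a one-step [4+2] heteroannulation of (Z)-3-iodoacrylic acid 6 (O1, C2, C3, C4) with 1-acetoxybuta-1,3-diene 7 (C5, C6, C1′, C2′). C4–C5 and O1–C6 are made together, C6 is set, and the E/Z mixture of 7 converges.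
3. Enabling feature: ring atoms C5 and C6 plus chain atoms C1′ and C2′ (oxygen-bearing) form a masked 1-oxybuta-1,3-diene. C6 can therefore be the terminus of a C6–C1′–C2′ π-allyl, placed for six-membered closure by the carboxylate of the (Z)-acrylate unit O1–C2(=O)–C3=C4.
4. Ketone 5 comes from decanal 1 by Keck allylation, PMB protection and Wacker oxidation.
5. Ring order: the dihydropyranone is the only ring; it is formed in step 4 and carried through aldol, reduction and deprotection.

Key step: step 4

Assumption: the lactone is numbered O1, C2–C6 and the side chain C1′–C15′; the target is read as (6S)-6-[(2S,4S,6R)-2,4,6-trihydroxypentadecyl]-5,6-dihydro-2H-pyran-2-one, and commercial 1-acetoxybuta-1,3-diene is taken as its E/Z mixture.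

**Route**

Step 1
Reactants: 1 decanal; 2 allyltributylstannane
Product: 3 (R)-tridec-1-en-4-ol
Conditions: (S)-BINOL (10 mol %), Ti(OiPr)4 (10 mol %), 4 Å MS, CH2Cl2, −20 °C; aq NaHCO3
Reagents that add atoms: none
Why: Keck asymmetric allylation, in which the (S)-BINOL–titanium Lewis acid should deliver the allyl group to one face of the unbranched aldehyde and so set C6′ (R).

Step 2
Reactants: 3 (R)-tridec-1-en-4-ol
Product: 4 (R)-1-methoxy-4-[(tridec-1-en-4-yloxy)methyl]benzene
Conditions: NaH, PMBCl, n-Bu4NI (cat.), THF/DMF, 0 °C to rt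
Reagents that add atoms: 4-methoxybenzyl chloride, COc1ccc(CCl)cc1
Why: Williamson etherification of the sodium alkoxide leaves the stereocenter untouched and installs the benzylic ether that the later 1,5-anti aldol induction requires.

Step 3
Reactants: 4 (R)-1-methoxy-4-[(tridec-1-en-4-yloxy)methyl]benzene
Product: 5 (R)-4-[(4-methoxybenzyl)oxy]tridecan-2-one
Conditions: PdCl2 (10 mol %), CuCl (20 mol %), O2 (1 atm), DMF/H2O (7:1), rt
Reagents that add atoms: water, O
Why: Wacker–Tsuji oxidation, in which Markovnikov hydroxypalladation of the terminal alkene should give the methyl ketone while the PMB ether and C6′ are inert.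

Step 4
Reactants: 6 (Z)-3-iodoacrylic acid; 7 1-acetoxybuta-1,3-diene (E/Z mixture, 2 equiv)
Product: 8 (E)-2-[(2S)-6-oxo-3,6-dihydro-2H-pyran-2-yl]ethenyl acetate
Conditions: Pd2(dba)3 (2.5 mol %), chiral BINOL-derived phosphoramidite (6 mol %), K2CO3 (2 equiv), toluene/DMF (4:1), 60 °C
Reagents that add atoms: none
Why: Proposed new method: zerovalent palladium inserts into the C–I bond of the potassium salt of 6 with retention of the Z geometry, the alkenylpalladium adds across the unsubstituted terminal C=C of 7 so that the alkenyl carbon bonds to the CH2 terminus (C4–C5), and the resulting divalent 1-acetoxy-π-allylpalladium over C6–C1′–C2′ is closed by the tethered carboxylate at C6 (O1–C6) with release of zerovalent palladium. The closest known reaction type is the Larock heteroannulation of 1,3-dienes by iodoarenes and iodoalkenes that carry an OH, NHR or CO2H group (racemic), together with the enantioselective palladium-catalysed heteroannulation of 1,3-dienes by 2-haloanilines and 2-halophenols under chiral monophosphorus ligands; what is unprecedented is ligand control in the carboxylate case with an acyloxy diene. The lactone closes in a 6-exo mode onto the allyl terminus (formal [4+2], four ring atoms from 6 and two from 7), whereas attack at the acetoxy-bearing terminus would need an eight-membered ring and should not compete. C6 is set in the C–O bond-forming step by the chiral phosphoramidite on palladium, and the ligand antipode that leads to the 6S lactone is the one to be used. The step is stereoconvergent: both geometric isomers of 7 and the diastereomeric allyl complexes should interconvert by η3–η1–η3 shifts faster than ring closure and funnel through the syn,syn-allyl complex to the single (E)-enol acetate and one C6 configuration. Regioselective insertion is secured by the bias of the diene for attack at its CH2 terminus (it gives the stabilised allyl), and β-hydride elimination to a triene should be outrun by the intramolecular carboxylate capture.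

Step 5
Reactants: 8 (E)-2-[(2S)-6-oxo-3,6-dihydro-2H-pyran-2-yl]ethenyl acetate
Product: 10 2-[(2S)-6-oxo-3,6-dihydro-2H-pyran-2-yl]acetaldehyde, via enol 9 (not isolated)
Conditions: Novozym 435 (immobilised lipase B of Candida antarctica), EtOH (2 equiv), MTBE, 25 °C; filter, evaporate, use crude
Reagents that add atoms: none
Why: Lipase-catalysed transesterification in which the enol acetate acts as an activated acyl donor toward ethanol and the released enol tautomerises to the aldehyde under neutral conditions, so the base-sensitive β-acyloxy aldehyde and C6 are not endangered.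

Step 6
Reactants: 5 (R)-4-[(4-methoxybenzyl)oxy]tridecan-2-one; 10 2-[(2S)-6-oxo-3,6-dihydro-2H-pyran-2-yl]acetaldehyde
Product: 13 (6S)-6-[(2R,6R)-2-hydroxy-6-[(4-methoxybenzyl)oxy]-4-oxopentadecyl]-5,6-dihydro-2H-pyran-2-one, via boron enolate 11 (not isolated), via boron aldolate 12 (not isolated)
Conditions: c-Hex2BCl, Et3N, Et2O, 0 °C; then 10, −78 °C; MeOH/pH 7 buffer/H2O2, 0 °C
Reagents that add atoms: none
Why: Boron-mediated aldol addition of a methyl ketone, in which the β-PMB-oxy group of the dicyclohexylboron enolate should direct 1,5-anti induction and so set C2′ anti to the C6′ oxygen (the weak 1,3-anti preference of the aldehyde points the same way), without strong base.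

Step 7
Reactants: 13 (6S)-6-[(2R,6R)-2-hydroxy-6-[(4-methoxybenzyl)oxy]-4-oxopentadecyl]-5,6-dihydro-2H-pyran-2-one
Product: 15 (6S)-6-[(2S,4R,6R)-2,4-dihydroxy-6-[(4-methoxybenzyl)oxy]pentadecyl]-5,6-dihydro-2H-pyran-2-one, via diethylboron chelate 14 (not isolated)
Conditions: Et2BOMe, THF/MeOH (4:1), −78 °C; NaBH4, −78 °C; AcOH; MeOH co-evaporation
Reagents that add atoms: none
Why: Narasaka–Prasad reduction, in which the C2′–O–BEt2 chelate to the ketone should take external hydride axially to give the 2′,4′-syn diol, while the conjugated lactone is inert to NaBH4 at −78 °C and the PMB-capped C6′ oxygen cannot compete as a directing group.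

Step 8
Reactants: 15 (6S)-6-[(2S,4R,6R)-2,4-dihydroxy-6-[(4-methoxybenzyl)oxy]pentadecyl]-5,6-dihydro-2H-pyran-2-one
Product: 16 (6S)-6-[(2S,4S,6R)-2,4,6-trihydroxypentadecyl]-5,6-dihydro-2H-pyran-2-one
Conditions: DDQ, CH2Cl2/pH 7 buffer (10:1), 0 °C
Reagents that add atoms: none
Why: Oxidative PMB ether cleavage by hydride abstraction and hydrolysis of the oxocarbenium ion in the wet medium, neutral conditions that should spare the unsaturated lactone and all four stereocenters.

**Compound list**

1 | decanal | CCCCCCCCCC=O | starting material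
2 | allyltributylstannane | C=CC[Sn](CCCC)(CCCC)CCCC | starting material
3 | (R)-tridec-1-en-4-ol | CCCCCCCCC[C@@H](O)CC=C | intermediate
4 | (R)-1-methoxy-4-[(tridec-1-en-4-yloxy)methyl]benzene | CCCCCCCCC[C@@H](OCc1ccc(OC)cc1)CC=C | intermediate
5 | (R)-4-[(4-methoxybenzyl)oxy]tridecan-2-one | CCCCCCCCC[C@@H](OCc1ccc(OC)cc1)CC(C)=O | intermediate
6 | (Z)-3-iodoacrylic acid | OC(=O)/C=C\I | starting material
7 | 1-acetoxybuta-1,3-diene (E/Z mixture) | CC(=O)OC=CC=C | starting material
8 | (E)-2-[(2S)-6-oxo-3,6-dihydro-2H-pyran-2-yl]ethenyl acetate | CC(=O)O/C=C/[C@@H]1CC=CC(=O)O1 | intermediate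
9 | (S)-6-[(E)-2-hydroxyethenyl]-5,6-dihydro-2H-pyran-2-one (enol, not isolated) | O/C=C/[C@@H]1CC=CC(=O)O1 | intermediate
10 | 2-[(2S)-6-oxo-3,6-dihydro-2H-pyran-2-yl]acetaldehyde | O=CC[C@@H]1CC=CC(=O)O1 | intermediate
11 | (R)-dicyclohexyl{[4-[(4-methoxybenzyl)oxy]tridec-1-en-2-yl]oxy}borane (boron enolate of 5, not isolated) | CCCCCCCCC[C@@H](OCc1ccc(OC)cc1)CC(=C)OB(C1CCCCC1)C1CCCCC1 | intermediate
12 | 2′-O-dicyclohexylboryl derivative of 13 (boron aldolate, not isolated) | CCCCCCCCC[C@@H](OCc1ccc(OC)cc1)CC(=O)C[C@H](OB(C2CCCCC2)C2CCCCC2)C[C@@H]1CC=CC(=O)O1 | intermediate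
13 | (6S)-6-[(2R,6R)-2-hydroxy-6-[(4-methoxybenzyl)oxy]-4-oxopentadecyl]-5,6-dihydro-2H-pyran-2-one | CCCCCCCCC[C@@H](OCc1ccc(OC)cc1)CC(=O)C[C@H](O)C[C@@H]1CC=CC(=O)O1 | intermediate
14 | 2′-O-diethylboryl derivative of 13, chelated to the C4′ ketone (not isolated) | CCCCCCCCC[C@@H](OCc1ccc(OC)cc1)CC(=O)C[C@H](OB(CC)CC)C[C@@H]1CC=CC(=O)O1 | intermediate
15 | (6S)-6-[(2S,4R,6R)-2,4-dihydroxy-6-[(4-methoxybenzyl)oxy]pentadecyl]-5,6-dihydro-2H-pyran-2-one | CCCCCCCCC[C@@H](OCc1ccc(OC)cc1)C[C@H](O)C[C@H](O)C[C@@H]1CC=CC(=O)O1 | intermediate
16 | (6S)-6-[(2S,4S,6R)-2,4,6-trihydroxypentadecyl]-5,6-dihydro-2H-pyran-2-one | CCCCCCCCC[C@@H](O)C[C@H](O)C[C@H](O)C[C@@H]1CC=CC(=O)O1 | target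

**Step count and risks**

Total steps: 8. Longest linear sequence: 6 steps (1, 2, 3, 6, 7, 8); the lactone branch (4, 5) joins at step 6.

Steps most likely to fail:

1) Step 4 (key step, proposed new method). What may go wrong: insufficient ligand control over the face of C–O bond formation, loss of enantiomeric purity through reversible ionisation of the allylic lactone C–O bond by zerovalent palladium, or β-hydride elimination before ring closure. The fallback uses only known chemistry and closes the ring by metathesis instead of heteroannulation. It sets out from allyltributylstannane 2, which is added under the Keck conditions of step 1 [(S)-BINOL, Ti(OiPr)4, same facial sense] to commercial 3-[(tert-butyldimethylsilyl)oxy]propanal to give (S)-1-[(tert-butyldimethylsilyl)oxy]hex-5-en-3-ol F1. Acylation with acryloyl chloride and Et3N should give (S)-1-[(tert-butyldimethylsilyl)oxy]hex-5-en-3-yl acrylate F2. Ring-closing metathesis with the second-generation Grubbs catalyst (CH2Cl2, 40 °C) should give (S)-6-{2-[(tert-butyldimethylsilyl)oxy]ethyl}-5,6-dihydro-2H-pyran-2-one F3. HF·pyridine should free (S)-6-(2-hydroxyethyl)-5,6-dihydro-2H-pyran-2-one F4, and Dess–Martin periodinane should oxidise it to aldehyde 10, where the route is rejoined before step 6.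

2) Step 6. What may go wrong: amine- or boron-induced β-elimination of the lactone carboxylate from the aldehyde (ring opening), or weak 1,5-induction. The fallback moves stereocontrol from the enolate to the aldehyde and works under Lewis acid instead of amine base. It sets out from ketone 5, which is converted with LiN(SiMe3)2 and Me3SiCl (THF, −78 °C) into (R)-{[4-[(4-methoxybenzyl)oxy]tridec-1-en-2-yl]oxy}trimethylsilane F5. A Mukaiyama aldol of this enol silane with aldehyde 10 (BF3·OEt2, CH2Cl2, −78 °C) should proceed through an open transition state with 1,3-anti induction from the C6 oxygen and give 13 after aqueous work-up, where the route is rejoined before step 7.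

3) Step 5. What may go wrong: slow acyl transfer from the substituted enol ester, competing enzymatic alcoholysis of the lactone, or decomposition of the free aldehyde by β-elimination on concentration. The fallback replaces the enzymatic unmasking by acid-catalysed transacetalisation to a storable acetal. It sets out from enol acetate 8, which with pyridinium p-toluenesulfonate, MeOH and HC(OMe)3 should give (S)-6-(2,2-dimethoxyethyl)-5,6-dihydro-2H-pyran-2-one F6. This acetal is hydrolysed (LiBF4, wet MeCN) immediately before use to aldehyde 10, where the route is rejoined before step 6.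

**Further compounds**

F1 | step 4 | (S)-1-[(tert-butyldimethylsilyl)oxy]hex-5-en-3-ol | CC(C)(C)[Si](C)(C)OCC[C@@H](O)CC=C
F2 | step 4 | (S)-1-[(tert-butyldimethylsilyl)oxy]hex-5-en-3-yl acrylate | CC(C)(C)[Si](C)(C)OCC[C@@H](OC(=O)C=C)CC=C
F3 | step 4 | (S)-6-{2-[(tert-butyldimethylsilyl)oxy]ethyl}-5,6-dihydro-2H-pyran-2-one | CC(C)(C)[Si](C)(C)OCC[C@@H]1CC=CC(=O)O1
F4 | step 4 | (S)-6-(2-hydroxyethyl)-5,6-dihydro-2H-pyran-2-one | OCC[C@@H]1CC=CC(=O)O1
F5 | step 6 | (R)-{[4-[(4-methoxybenzyl)oxy]tridec-1-en-2-yl]oxy}trimethylsilane | CCCCCCCCC[C@@H](OCc1ccc(OC)cc1)CC(=C)O[Si](C)(C)C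
F6 | step 5 | (S)-6-(2,2-dimethoxyethyl)-5,6-dihydro-2H-pyran-2-one | COC(OC)C[C@@H]1CC=CC(=O)O1
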